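## Structural features

Conneotricone is a tetracyclic depsidone. Two benzene rings, ring A and ring B, are joined by an aryl ester (carbonyl C11 on ring A, O10 on ring B) and by a diaryl ether (O5), which close a seven-membered dibenzo[b,e][1,4]dioxepin-11-one; a γ-lactone (phthalide) is fused to ring B. The numbering of that ring system is used throughout. Ring A (C11a, C1–C4, C4a) carries the lactone carbonyl at C11a, methyl at C1, a phenol at C3, a free carboxylic acid at C4 and the ether oxygen at C4a. Ring B (C5a, C6–C9, C9a) is hexasubstituted: ether oxygen at C5a, phthalide CH2 at C6, phthalide carbonyl at C7, phenol at C8, hydroxymethyl at C9 and the ester oxygen at C9a. There is no stereocentre, so the problem is regiochemistry and functional-group compatibility. The fragile groups are the aryl ester (base, nucleophiles), the C9 hydroxymethyl between two oxygen-bearing carbons (ionisation to an o-quinone methide, hydrogenolysis, ether formation with alcohols) and the salicylic-type acid at C4 (decarboxylation). The real difficulty is threefold: ring B has no free position, the ether links two carbons that each have two ortho substituents, and both ring A carboxyl carbons lie ortho to the ether oxygen, so either could lactonise onto ring B. The key step exploits the ring B pattern in which the oxygens on C9a and C8 are meta, the CH2O-bearing C9 lies between them and the ether oxygen on C5a is next to C9a. A vinylketene (supplying C9a, C7, C6, C5a) and a siloxyalkyne (supplying C9, C8) give exactly this pattern.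

## Logic of the disconnections

**30 to 28.** The phthalide acyl C–O bond (C7 carboxyl carbon to the oxygen on the C6 methylene) and four O–benzyl bonds are cut together. A 2-(hydroxymethyl)benzoic acid closes to the phthalide on its own, so one Lewis-acid debenzylation can be the last step and the sensitive C9 hydroxymethyl stays masked until then. The forward step must cleave two alkyl benzyl ethers, one aryl benzyl ether and one benzyl ester without ionising the C9 benzylic C–O bond. For that reason O3 is protected as benzyl, not methyl, and the C6 oxygen as plain benzyl, not 4-methoxybenzyl, so that one low-temperature reagent removes everything.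

**28 to 27 to 26 to 25.** No skeletal bond is cut between 28 and 27: the C7 carbon is returned to the aldehyde level. The depsidone ester C11–O10 is then cut (27 to 26) and C11 is re-masked as an allyl ester (25). Lactonisation to a seven-membered ring is far easier than intermolecular esterification of two di-ortho-substituted partners. The two ring A carboxyl carbons must be distinguishable (allyl on C11, benzyl on the C4 carboxyl). The C7 aldehyde is oxidised only after lactonisation, so that a single free acid is present at each stage.

**25 to 24 to 23.** The bond between C7 and its formyl carbon is cut, then the O8–Si bond is restored. C7 is the only C–H of ring B and lies ortho to the C8 phenol, so a phenol-directed formylation must go there. Formylation is placed before lactonisation so that no aryl ester meets amine and methanol at reflux.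

**23 to 15 + 18 (key disconnection).** Three ring B bonds are cut: C9a–C9, C8–C7 and C9a–C5a. In addition C6 is returned from C7 to the carbonyl carbon (reverse of the Wolff shift). Ring B dissolves into a diazo enone and a siloxyalkyne, and five of its six substituents, including the diaryl ether, are fixed by the connectivity of two open-chain pieces. The forward step needs a regioselective (2+2) addition of the polarised alkyne and a clean photochemical ketene generation in the presence of the ring A esters.

**18 to 16.** The O–Si bond and the C(sp)–O bond are cut: the ynol oxygen comes from oxidation of the acetylide of commercial 16.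

**15 to 13.** The bond between the carbonyl carbon and the diazo carbon is cut (acylation of diazomethane through 14).

**13 to 12.** The acid is freed from a tert-butyl ester. Acidolysis is the one ester cleavage that leaves the allyl and benzyl benzoates and the base-sensitive β-aryloxy acrylate untouched.

**12 to 6 + 11.** The vinyl C–O bond between the ring A oxygen and the enol carbon is cut. The future diaryl ether oxygen is thus attached to an unhindered sp2 CH by addition–elimination, not by coupling two crowded arenes. The demand is that a weak, hindered phenoxide attacks carbon and not sulfur.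

**11 to 9 to 7 + 8.** The O–S bond and the bond between the α-carbon and the formyl carbon are cut (Claisen formylation), then the benzyl ether C–O bond (oxa-Michael addition).

**6 to 5 to 4 to 3 to 2 to 1.** In turn: the benzyl ester C–O bond, the oxidation level of the new carbon, the C–C bond between C4 and that carbon (ortho-formylation directed by the phenol that later becomes O5), the benzyl ether at O3 and the allyl ester. All of ring A comes from 1; regiochemistry rests on the hydrogen-bonded 2-OH of the orsellinate and on the single free position ortho to it.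

## Other disconnections considered

**Alternative 1:** The cut is at the depside ester bond C11–O10 and at the ring A bond C11a–C1. In the forward direction the dioxinone A3 would be heated with the ring B bromophenol A2. Loss of acetone gives an acylketene that the phenol captures, and the aryl triketo ester would close ring A by aldol condensation and dehydration to the depside A1.
- In favour: ketene capture esterifies a hindered phenol under neutral conditions, so the most crowded acyl C–O bond is made early and without activating a di-ortho-substituted benzoic acid. Ring A arrives with both oxygens and the benzyl ester in one operation. That is equal to the chosen plan in spirit (an arene is built, not substituted) and better in step count for ring A, which costs five steps in the chosen route.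
- Against: A3 has a methine flanked by three carbonyl groups, so enolisation there and competing aldol or O-cyclisation modes make the aromatisation less predictable than for unbranched keto-dioxinones. A2 is a pentasubstituted phthalide that has to be made by successive substitutions of a benzene ring, which the chosen plan avoids for ring B. A1 still lacks the diaryl ether; closing it needs an Ullmann-type coupling of a phenol hydrogen-bonded between two esters with a di-ortho-substituted bromide, under base and heat, where the aryl ester can cleave or undergo Smiles rearrangement.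
- Comparison: on structure, alternative 1 builds the simpler ring and leaves the hexasubstituted one to classical methods. On mechanism, ionic ketene capture and aldol chemistry are operationally simpler than a photochemical cascade, a point for the alternative, but its hardest bond (the ether) comes last, whereas the chosen plan makes it first on an open-chain carbon. On step economy the two are probably similar: shorter for ring A, longer for ring B and the end game.

**Alternative 2:** The cut is at the ether bond C4a–O5 and at the bond between C4 and its carboxyl carbon. In the forward direction CsF under CO2 would desilylate the ring B oxygen of the ester A5 and generate the ring A aryne across C4–C4a. The phenoxide adds at C4a (seven-membered ring) and the C4 aryl anion takes up CO2 to give the depsidone acid A4.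
- In favour: this is the shortest end game of all. The ether and the free C4 acid appear in one step, so ring A needs no pair of orthogonal esters, which is better than the chosen plan. The tether and the C3 methoxy group (nucleophiles add distal to an alkoxy group on an aryne) direct the addition the same way.
- Against: aryne–nucleophile–CO2 couplings are established mainly for nitrogen nucleophiles and intermolecular cases; here the aryl anion can be protonated before it meets CO2. The freed phenoxide sits ortho to the ester oxygen on ring B, so O-to-O acyl migration could scramble which oxygen is acylated and lead to the regioisomeric depsidone. Fluoride also threatens the aryl ester. A5 needs a pentasubstituted silylaryl triflate and a fully substituted ring B catechol monoester, both made by stepwise arene substitution.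
- Comparison: on structure it shares with the chosen plan the idea of closing the seven-membered ring late, and it is superior in not needing ester differentiation. On mechanism its key step stacks three events whose order cannot be enforced, whereas the chosen cascade is unimolecular after the (2+2) step and its regiochemistry is set by alkyne polarisation. On step economy the end game is shorter, but the two precursors are longer than those of the chosen plan.

**Alternative 3:** The cut is at the bond between C9 and its hydroxymethyl carbon and, in masked form, at the ester bond O10–C11. In the forward direction the iodophenol A7 and the arylacetylene A8 would couple under PdCl2(PPh3)2 and CuI and cyclise to the 2-arylbenzofuran A6. Oxidative cleavage of the furan double bond would later unveil the C11 ester carbonyl and a formyl group on C9.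
- In favour: Sonogashira coupling with cyclisation is among the most dependable ways to join two elaborate arenes, and iodide reacts before bromide. The crowded ester is never made by acylation. On predictability of the key step this alternative is better than the chosen plan.
- Against: A7 is a hexasubstituted benzene with iodine, bromine, hydroxyl, methoxy and the phthalide, to be built by a long series of regioselective halogenations. The furan cleavage must spare two electron-rich rings. Reduction of the resulting formyl group next to the aryl ester invites acyl migration to the new benzylic alkoxide. The diaryl ether still has to be closed by a late Ullmann-type reaction at a di-ortho-substituted bromide, as in alternative 1.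
- Comparison: on structure it fixes the C9 carbon and the ester elegantly but leaves the ether and all of ring B to substitution chemistry. On mechanism it uses well-understood palladium and copper catalysis against a pericyclic cascade. On step economy it is clearly longer, because neither ring is built from acyclic material.

Key step: step 12

Remark: orsellinic acid, benzyl alcohol, tert-butyl acrylate and benzyl propargyl ether are taken as the commercial starting materials. The Z enol ether geometry drawn for 11–15 follows from the chelated enolate and a retentive addition–elimination; it is not an element of the target and an E component would give the same arene. ArA denotes the ring A aryl group 2-[(allyloxy)carbonyl]-5-(benzyloxy)-6-[(benzyloxy)carbonyl]-3-methylphenyl.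

## Route

Step 1
Reactants: 1 orsellinic acid (2,4-dihydroxy-6-methylbenzoic acid)
Product: 2 allyl 2,4-dihydroxy-6-methylbenzoate
Conditions: allyl bromide, KHCO3, DMF, rt
Reagents that add atoms: allyl bromide, C=CCBr
Why: Carboxylate O-alkylation (SN2); KHCO3 ionises only the carboxylic acid, so both phenols stay free, and room temperature avoids the decarboxylation to which orsellinic acid is prone.

Step 2
Reactants: 2 allyl 2,4-dihydroxy-6-methylbenzoate
Product: 3 allyl 4-(benzyloxy)-2-hydroxy-6-methylbenzoate
Conditions: BnBr (1.05 equiv), K2CO3, acetone, reflux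
Reagents that add atoms: benzyl bromide, BrCc1ccccc1
Why: Williamson etherification; the 2-OH is hydrogen-bonded to the ester carbonyl, so the 4-OH is alkylated selectively, as is usual for orsellinates.

Step 3
Reactants: 3 allyl 4-(benzyloxy)-2-hydroxy-6-methylbenzoate
Product: 4 allyl 4-(benzyloxy)-3-formyl-2-hydroxy-6-methylbenzoate
Conditions: MgCl2, Et3N, (CH2O)n, MeCN, reflux; aq. HCl work-up
Reagents that add atoms: paraformaldehyde (formaldehyde unit), C=O
Why: Magnesium-mediated ortho-formylation of a phenol (Casiraghi–Skattebøl reaction): formaldehyde is delivered within the magnesium phenoxide to the only free position ortho to the hydroxyl, and a second formaldehyde oxidises the benzylic alkoxide. The position is further activated by the adjacent benzyloxy group.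

Step 4
Reactants: 4 allyl 4-(benzyloxy)-3-formyl-2-hydroxy-6-methylbenzoate
Product: 5 6-(benzyloxy)-2-hydroxy-4-methyl-3-[(allyloxy)carbonyl]benzoic acid
Conditions: NaClO2, NaH2PO4, 2-methyl-2-butene, t-BuOH/THF/H2O, 0 °C to rt
Reagents that add atoms: sodium chlorite, [Na+].[O-]Cl=O
Why: Pinnick oxidation of the aldehyde through its chlorous acid adduct; 2-methyl-2-butene removes HOCl, so neither the arene nor the allyl group is chlorinated.

Step 5
Reactants: 5 6-(benzyloxy)-2-hydroxy-4-methyl-3-[(allyloxy)carbonyl]benzoic acid
Product: 6 1-allyl 3-benzyl 4-(benzyloxy)-2-hydroxy-6-methylbenzene-1,3-dicarboxylate (ArA–OH)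
Conditions: BnBr (1.05 equiv), KHCO3, DMF, rt
Reagents that add atoms: benzyl bromide, BrCc1ccccc1
Why: Carboxylate alkylation under bicarbonate; the phenol, hydrogen-bonded between two carbonyl groups, is not alkylated, and the two ring A carboxyl carbons are now distinguished as allyl and benzyl esters.

Step 6
Reactants: 7 benzyl alcohol; 8 tert-butyl acrylate
Product: 9 tert-butyl 3-(benzyloxy)propanoate
Conditions: NaH (5 mol %), THF, 0 °C to rt
Reagents that add atoms: none
Why: Base-catalysed oxa-Michael addition of the benzyl alkoxide to the acrylate; the tert-butyl ester resists transesterification.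

Step 7
Reactants: 9 tert-butyl 3-(benzyloxy)propanoate
Product: 11 tert-butyl (2Z)-2-[(benzyloxy)methyl]-3-[(4-methylbenzenesulfonyl)oxy]prop-2-enoate, via lithium formyl-ester enolate 10 (not isolated)
Conditions: LiN(iPr)2, THF, −78 °C; HCO2Et, −78 to −20 °C; TsCl, −20 to 0 °C
Reagents that add atoms: ethyl formate, CCOC=O; 4-methylbenzenesulfonyl chloride, Cc1ccc(cc1)S(Cl)(=O)=O
Why: Crossed Claisen formylation of the ester enolate, kept cold so that β-elimination of benzyloxide does not compete, followed by O-sulfonylation of the chelated formyl-ester enolate, which should give the Z enol tosylate in one flask.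

Step 8
Reactants: 6 1-allyl 3-benzyl 4-(benzyloxy)-2-hydroxy-6-methylbenzene-1,3-dicarboxylate; 11 tert-butyl (2Z)-2-[(benzyloxy)methyl]-3-[(4-methylbenzenesulfonyl)oxy]prop-2-enoate
Product: 12 tert-butyl (2Z)-3-(ArA-oxy)-2-[(benzyloxy)methyl]prop-2-enoate
Conditions: Cs2CO3, DMF, 50 °C
Reagents that add atoms: none
Why: Nucleophilic vinylic substitution by addition–elimination: the phenoxide adds to the β-carbon of the β-sulfonyloxy acrylate and tosylate leaves, with retention expected for a good leaving group. The future diaryl ether oxygen is thus attached to an open-chain CH and not to a crowded arene.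

Step 9
Reactants: 12 tert-butyl (2Z)-3-(ArA-oxy)-2-[(benzyloxy)methyl]prop-2-enoate
Product: 13 (2Z)-3-(ArA-oxy)-2-[(benzyloxy)methyl]prop-2-enoic acid
Conditions: CF3CO2H, CH2Cl2, 0 °C to rt
Reagents that add atoms: none
Why: Acidolysis of the tert-butyl ester with loss of isobutene (E1); benzyl ethers, the hindered allyl and benzyl benzoates and the β-aryloxy acrylate are inert under these conditions, and no hydroxide is used that could displace the aryloxide.

Step 10
Reactants: 13 (2Z)-3-(ArA-oxy)-2-[(benzyloxy)methyl]prop-2-enoic acid
Product: 15 (3Z)-4-(ArA-oxy)-3-[(benzyloxy)methyl]-1-diazobut-3-en-2-one, via acid chloride 14 (not isolated)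
Conditions: (COCl)2, DMF (cat.), CH2Cl2, 0 °C to rt; concentrate; CH2N2 (excess), Et2O, 0 °C
Reagents that add atoms: diazomethane, C=[N+]=[N-]
Why: Acid chloride formation through the chloroiminium reagent, then acylation of diazomethane (first stage of the Arndt–Eistert sequence), with excess diazomethane taking up HCl. The trisubstituted, β-oxygenated double bond is a poor dipolarophile, so pyrazoline formation should not compete at 0 °C.

Step 11
Reactants: 16 benzyl propargyl ether [3-(benzyloxy)prop-1-yne]
Product: 18 3-(benzyloxy)-1-[(triisopropylsilyl)oxy]prop-1-yne, via lithium ynolate 17 (not isolated)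
Conditions: LiN(SiMe3)2 (2.2 equiv), THF, −78 °C; t-BuOOH, −78 to 0 °C; iPr3SiOTf, −78 to 0 °C
Reagents that add atoms: tert-butyl hydroperoxide, CC(C)(C)OO; triisopropylsilyl trifluoromethanesulfonate, CC(C)[Si](C(C)C)(C(C)C)OS(=O)(=O)C(F)(F)F
Why: The lithium acetylide is oxidised by lithium tert-butyl peroxide to the lithium ynolate, which the bulky silyl triflate captures on oxygen; this is an established route from terminal alkynes to triisopropylsilyloxyalkynes.

Step 12
Reactants: 15 (3Z)-4-(ArA-oxy)-3-[(benzyloxy)methyl]-1-diazobut-3-en-2-one; 18 3-(benzyloxy)-1-[(triisopropylsilyl)oxy]prop-1-yne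
Product: 23 6-(ArA-oxy)-2,5-bis[(benzyloxy)methyl]-3-[(triisopropylsilyl)oxy]phenol, via vinylketene 19 (not isolated), via siloxycyclobutenone 20 (not isolated), via dienylketene 21 (not isolated), via cyclohexadienone 22 (not isolated)
Conditions: hν (medium-pressure Hg lamp, Pyrex filter), 18 (2 equiv), ClCH2CH2Cl, rt; then 80 °C
Reagents that add atoms: none
Why: Excitation of the diazo enone (Pyrex filter, so that benzoate and benzyl chromophores stay dark) expels N2 with a 1,2-shift of the alkenyl carbon (photochemical Wolff rearrangement), which joins future C6 to C7 and gives vinylketene 19. The electron-rich alkyne 18 adds to the ketene C=C in a (2+2) cycloaddition: its nucleophilic carbon (bearing CH2OBn) bonds to the ketene carbonyl carbon and its oxygen-bearing carbon to the ketene α-carbon, giving the 4-alkenyl-3-siloxycyclobut-2-enone 20, with the alkenyl group on the sp3 carbon. Conrotatory four-electron opening of 20 (light or heat) gives dienylketene 21, which closes ring B by a disrotatory six-electron electrocyclisation between the ketene carbon and the aryloxy-bearing alkene terminus; tautomerisation of dienone 22 gives phenol 23. The net result is three new ring bonds (C9a–C9, C8–C7, C9a–C5a) and one six-membered carbocycle. The closest known reaction type is the Danheiser benzannulation in its photochemical Wolff variant with siloxyalkynes, which gives resorcinol monosilyl ethers. No stereocentre is formed; the enol ether geometry is lost on aromatisation, and the aryloxy group, though it points inward during closure, meets only the sp-hybridised ketene carbon. The selectivity needed is the regiochemistry of the (2+2) step, which the polarisation of the siloxyalkyne secures: the silyloxy group ends meta to the new phenol with the CH2OBn carbon between them. The final heating completes the opening of any 20 that survives irradiation.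

Step 13
Reactants: 23 6-(ArA-oxy)-2,5-bis[(benzyloxy)methyl]-3-[(triisopropylsilyl)oxy]phenol
Product: 24 4-(ArA-oxy)-2,5-bis[(benzyloxy)methyl]benzene-1,3-diol
Conditions: Bu4NF, AcOH, THF, 0 °C
Reagents that add atoms: none
Why: Fluoride cleavage of the aryl silyl ether, driven by the Si–F bond; acetic acid buffers the phenoxides, and benzyl ethers and the hindered esters are untouched.

Step 14
Reactants: 24 4-(ArA-oxy)-2,5-bis[(benzyloxy)methyl]benzene-1,3-diol
Product: 25 5-(ArA-oxy)-3,6-bis[(benzyloxy)methyl]-2,4-dihydroxybenzaldehyde
Conditions: MgCl2, Et3N, (CH2O)n, THF, reflux; aq. HCl work-up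
Reagents that add atoms: paraformaldehyde (formaldehyde unit), C=O
Why: Casiraghi–Skattebøl ortho-formylation; future C7 is the only unsubstituted ring B carbon and lies ortho to the freed phenol, while ring A has no free phenol and is not attacked. It is done before lactonisation so that no aryl ester is exposed to amine and methanol.

Step 15
Reactants: 25 5-(ArA-oxy)-3,6-bis[(benzyloxy)methyl]-2,4-dihydroxybenzaldehyde
Product: 26 4-(benzyloxy)-3-[(benzyloxy)carbonyl]-2-{2,5-bis[(benzyloxy)methyl]-3-formyl-4,6-dihydroxyphenoxy}-6-methylbenzoic acid
Conditions: Pd(PPh3)4 (5 mol %), TolSO2Na, THF/MeOH, rt; aq. HCl work-up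
Reagents that add atoms: none
Why: Tsuji–Trost deallylation: zerovalent palladium ionises the allyl ester to a π-allyl complex that the sulfinate captures; this neutral scavenger leaves the aldehyde and the phenols alone, and the benzyl ester is inert.

Step 16
Reactants: 26 4-(benzyloxy)-3-[(benzyloxy)carbonyl]-2-{2,5-bis[(benzyloxy)methyl]-3-formyl-4,6-dihydroxyphenoxy}-6-methylbenzoic acid
Product: 27 benzyl 3-(benzyloxy)-6,9-bis[(benzyloxy)methyl]-7-formyl-8-hydroxy-1-methyl-11-oxo-11H-dibenzo[b,e][1,4]dioxepine-4-carboxylate
Conditions: DCC, DMAP (cat.), CH2Cl2 (0.005 M), 0 °C to rt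
Reagents that add atoms: none
Why: Steglich-type carbodiimide lactonisation; only the phenol ortho to the diaryl ether oxygen can reach the activated acid (seven-membered ring), the other phenol being remote and hydrogen-bonded to the aldehyde, and dilution suppresses oligomers.

Step 17
Reactants: 27 benzyl 3-(benzyloxy)-6,9-bis[(benzyloxy)methyl]-7-formyl-8-hydroxy-1-methyl-11-oxo-11H-dibenzo[b,e][1,4]dioxepine-4-carboxylate
Product: 28 3-(benzyloxy)-4-[(benzyloxy)carbonyl]-6,9-bis[(benzyloxy)methyl]-8-hydroxy-1-methyl-11-oxo-11H-dibenzo[b,e][1,4]dioxepine-7-carboxylic acid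
Conditions: NaClO2, NaH2PO4, 2-methyl-2-butene, t-BuOH/THF/H2O, 0 °C to rt
Reagents that add atoms: sodium chlorite, [Na+].[O-]Cl=O
Why: Pinnick oxidation of the hindered salicylaldehyde in a weakly acidic buffer in which the depsidone ester is stable; it brings the future lactone carbonyl to the acid level next to the masked C6 hydroxymethyl group.

Step 18
Reactants: 28 3-(benzyloxy)-4-[(benzyloxy)carbonyl]-6,9-bis[(benzyloxy)methyl]-8-hydroxy-1-methyl-11-oxo-11H-dibenzo[b,e][1,4]dioxepine-7-carboxylic acid
Product: 30 conneotricone, via debenzylated hydroxy diacid 29 (not isolated)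
Conditions: BCl3, C6HMe5, CH2Cl2, −78 to 0 °C; then THF/H2O, rt
Reagents that add atoms: none
Why: BCl3 should cleave the aryl benzyl ether (assisted by chelation to the ortho carbonyl), the benzyl ester and both alkyl benzyl ethers at low temperature, with pentamethylbenzene trapping the benzyl cations. On aqueous work-up the 2-(hydroxymethyl)benzoic acid unit of 29 closes spontaneously to the phthalide and gives the target.

## Compound list

1 | orsellinic acid (2,4-dihydroxy-6-methylbenzoic acid) | Cc1cc(O)cc(O)c1C(=O)O | starting material
2 | allyl 2,4-dihydroxy-6-methylbenzoate | Cc1cc(O)cc(O)c1C(=O)OCC=C | intermediate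
3 | allyl 4-(benzyloxy)-2-hydroxy-6-methylbenzoate | Cc1cc(OCc2ccccc2)cc(O)c1C(=O)OCC=C | intermediate
4 | allyl 4-(benzyloxy)-3-formyl-2-hydroxy-6-methylbenzoate | Cc1cc(OCc2ccccc2)c(C=O)c(O)c1C(=O)OCC=C | intermediate
5 | 6-(benzyloxy)-2-hydroxy-4-methyl-3-[(allyloxy)carbonyl]benzoic acid | Cc1cc(OCc2ccccc2)c(C(=O)O)c(O)c1C(=O)OCC=C | intermediate
6 | 1-allyl 3-benzyl 4-(benzyloxy)-2-hydroxy-6-methylbenzene-1,3-dicarboxylate (ArA–OH) | Cc1cc(OCc2ccccc2)c(C(=O)OCc2ccccc2)c(O)c1C(=O)OCC=C | intermediate
7 | benzyl alcohol | OCc1ccccc1 | starting material
8 | tert-butyl acrylate | C=CC(=O)OC(C)(C)C | starting material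
9 | tert-butyl 3-(benzyloxy)propanoate | CC(C)(C)OC(=O)CCOCc1ccccc1 | intermediate
10 | lithium (Z)-enolate of tert-butyl 3-(benzyloxy)-2-formylpropanoate | [Li+].[O-]/C=C(/COCc1ccccc1)C(=O)OC(C)(C)C | intermediate (not isolated)
11 | tert-butyl (2Z)-2-[(benzyloxy)methyl]-3-[(4-methylbenzenesulfonyl)oxy]prop-2-enoate | Cc1ccc(cc1)S(=O)(=O)O/C=C(/COCc1ccccc1)C(=O)OC(C)(C)C | intermediate
12 | tert-butyl (2Z)-3-(ArA-oxy)-2-[(benzyloxy)methyl]prop-2-enoate | Cc1cc(OCc2ccccc2)c(C(=O)OCc2ccccc2)c(O/C=C(/COCc2ccccc2)C(=O)OC(C)(C)C)c1C(=O)OCC=C | intermediate
13 | (2Z)-3-(ArA-oxy)-2-[(benzyloxy)methyl]prop-2-enoic acid | Cc1cc(OCc2ccccc2)c(C(=O)OCc2ccccc2)c(O/C=C(/COCc2ccccc2)C(=O)O)c1C(=O)OCC=C | intermediate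
14 | (2Z)-3-(ArA-oxy)-2-[(benzyloxy)methyl]prop-2-enoyl chloride | Cc1cc(OCc2ccccc2)c(C(=O)OCc2ccccc2)c(O/C=C(/COCc2ccccc2)C(Cl)=O)c1C(=O)OCC=C | intermediate (not isolated)
15 | (3Z)-4-(ArA-oxy)-3-[(benzyloxy)methyl]-1-diazobut-3-en-2-one | Cc1cc(OCc2ccccc2)c(C(=O)OCc2ccccc2)c(O/C=C(/COCc2ccccc2)C(=O)C=[N+]=[N-])c1C(=O)OCC=C | intermediate (precursor of the key step)
16 | benzyl propargyl ether [3-(benzyloxy)prop-1-yne] | C#CCOCc1ccccc1 | starting material
17 | lithium 3-(benzyloxy)prop-1-yn-1-olate | [Li+].[O-]C#CCOCc1ccccc1 | intermediate (not isolated)
18 | 3-(benzyloxy)-1-[(triisopropylsilyl)oxy]prop-1-yne | CC(C)[Si](C(C)C)(C(C)C)OC#CCOCc1ccccc1 | intermediate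
19 | 4-(ArA-oxy)-3-[(benzyloxy)methyl]buta-1,3-dien-1-one (vinylketene, aryloxy cis to the ketene arm) | Cc1cc(OCc2ccccc2)c(C(=O)OCc2ccccc2)c(O/C=C(/COCc2ccccc2)C=C=O)c1C(=O)OCC=C | intermediate (not isolated)
20 | 4-[2-(ArA-oxy)-1-[(benzyloxy)methyl]ethenyl]-2-[(benzyloxy)methyl]-3-[(triisopropylsilyl)oxy]cyclobut-2-en-1-one (racemic, aryloxy cis to the ring) | Cc1cc(OCc2ccccc2)c(C(=O)OCc2ccccc2)c(O/C=C(/COCc2ccccc2)C2C(=O)C(COCc3ccccc3)=C2O[Si](C(C)C)(C(C)C)C(C)C)c1C(=O)OCC=C | intermediate (not isolated)
21 | 6-(ArA-oxy)-2,5-bis[(benzyloxy)methyl]-3-[(triisopropylsilyl)oxy]hexa-1,3,5-trien-1-one (dienylketene, chain cis across the 3,4-double bond) | Cc1cc(OCc2ccccc2)c(C(=O)OCc2ccccc2)c(O/C=C(/COCc2ccccc2)\C=C(/C(COCc2ccccc2)=C=O)O[Si](C(C)C)(C(C)C)C(C)C)c1C(=O)OCC=C | intermediate (not isolated)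
22 | 6-(ArA-oxy)-2,5-bis[(benzyloxy)methyl]-3-[(triisopropylsilyl)oxy]cyclohexa-2,4-dien-1-one (racemic) | Cc1cc(OCc2ccccc2)c(C(=O)OCc2ccccc2)c(OC2C(=O)C(COCc3ccccc3)=C(O[Si](C(C)C)(C(C)C)C(C)C)C=C2COCc2ccccc2)c1C(=O)OCC=C | intermediate (not isolated)
23 | 6-(ArA-oxy)-2,5-bis[(benzyloxy)methyl]-3-[(triisopropylsilyl)oxy]phenol | Cc1cc(OCc2ccccc2)c(C(=O)OCc2ccccc2)c(Oc2c(COCc3ccccc3)cc(O[Si](C(C)C)(C(C)C)C(C)C)c(COCc3ccccc3)c2O)c1C(=O)OCC=C | intermediate (product of the key step)
24 | 4-(ArA-oxy)-2,5-bis[(benzyloxy)methyl]benzene-1,3-diol | Cc1cc(OCc2ccccc2)c(C(=O)OCc2ccccc2)c(Oc2c(COCc3ccccc3)cc(O)c(COCc3ccccc3)c2O)c1C(=O)OCC=C | intermediate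
25 | 5-(ArA-oxy)-3,6-bis[(benzyloxy)methyl]-2,4-dihydroxybenzaldehyde | Cc1cc(OCc2ccccc2)c(C(=O)OCc2ccccc2)c(Oc2c(COCc3ccccc3)c(C=O)c(O)c(COCc3ccccc3)c2O)c1C(=O)OCC=C | intermediate
26 | 4-(benzyloxy)-3-[(benzyloxy)carbonyl]-2-{2,5-bis[(benzyloxy)methyl]-3-formyl-4,6-dihydroxyphenoxy}-6-methylbenzoic acid | Cc1cc(OCc2ccccc2)c(C(=O)OCc2ccccc2)c(Oc2c(COCc3ccccc3)c(C=O)c(O)c(COCc3ccccc3)c2O)c1C(=O)O | intermediate
27 | benzyl 3-(benzyloxy)-6,9-bis[(benzyloxy)methyl]-7-formyl-8-hydroxy-1-methyl-11-oxo-11H-dibenzo[b,e][1,4]dioxepine-4-carboxylate | Cc1cc(OCc2ccccc2)c(C(=O)OCc2ccccc2)c2c1C(=O)Oc1c(COCc3ccccc3)c(O)c(C=O)c(COCc3ccccc3)c1O2 | intermediate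
28 | 3-(benzyloxy)-4-[(benzyloxy)carbonyl]-6,9-bis[(benzyloxy)methyl]-8-hydroxy-1-methyl-11-oxo-11H-dibenzo[b,e][1,4]dioxepine-7-carboxylic acid | Cc1cc(OCc2ccccc2)c(C(=O)OCc2ccccc2)c2c1C(=O)Oc1c(COCc3ccccc3)c(O)c(C(=O)O)c(COCc3ccccc3)c1O2 | intermediate
29 | 3,8-dihydroxy-6,9-bis(hydroxymethyl)-1-methyl-11-oxo-11H-dibenzo[b,e][1,4]dioxepine-4,7-dicarboxylic acid | Cc1cc(O)c(C(=O)O)c2c1C(=O)Oc1c(CO)c(O)c(C(=O)O)c(CO)c1O2 | intermediate (not isolated)
30 | conneotricone (depsidone with phthalide fused at C6–C7, 3,8-dihydroxy, 9-hydroxymethyl, 1-methyl, 4-carboxylic acid) | Cc1cc(O)c(C(=O)O)c2c1C(=O)Oc1c(CO)c(O)c3c(c1O2)COC3=O | target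

## Step count and risks

Total step count: 18. Longest linear sequence: 15 steps (steps 1–5, 8–10 and 12–18); steps 6–7 and step 11 are convergent branches.

Least certain steps:

**Step 12 (key step).** The vinylketene may be consumed unproductively (dimerisation, capture of the carbene by the neighbouring benzyloxymethyl oxygen before the Wolff shift, secondary photolysis of the aryl vinyl ether or of the product), because ketene generation and annulation share one irradiated flask. Fallback, from 15 back to 23: irradiate 15 alone in dilute CH2Cl2 at −20 °C so that 19 closes by four-electron electrocyclisation to 4-(ArA-oxy)-3-[(benzyloxy)methyl]cyclobut-2-en-1-one F1. Then heat F1 with 18 in toluene at 80–110 °C in the dark (thermal, first-generation form of the benzannulation); the aryloxy donor should rotate outward on ring opening, and the cascade then runs as in step 12 to 23.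

**Step 8.** The hindered, weakly nucleophilic phenoxide may attack sulfur instead of carbon (sulfonyl transfer giving the aryl tosylate), or addition may be too slow. Fallback, from 11 back to 12: treat 11 with DABCO in MeCN to form, by addition–elimination of the unhindered amine at carbon, the vinylammonium salt 1-[2-[(benzyloxy)methyl]-3-(tert-butoxy)-3-oxoprop-1-en-1-yl]-4-aza-1-azoniabicyclo[2.2.2]octane tosylate F2. Then combine F2 with 6 and Cs2CO3 in DMF at rt; the cationic acceptor has no sulfonyl group and is far more electrophilic, and the amine leaves to give 12 (its E/Z composition may differ, which is immaterial).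

**Step 10.** Dipolar cycloaddition of diazomethane to the conjugated double bond of 14 or 15, or conversion of 15 to a chloromethyl ketone if HCl is not scavenged, would erode the diazo ketone. Fallback, from 13 (through 14) back to 15: couple 14 with MeMgBr and Fe(acac)3 (cat.) in THF at −78 °C to the methyl ketone (3Z)-4-(ArA-oxy)-3-[(benzyloxy)methyl]but-3-en-2-one F3. Deprotonate F3 at the methyl group with LiN(SiMe3)2 and acylate with CF3CO2CH2CF3 to the diketone (5Z)-6-(ArA-oxy)-5-[(benzyloxy)methyl]-1,1,1-trifluorohex-5-ene-2,4-dione F4, which is not isolated. Treat F4 with MsN3, Et3N and H2O in MeCN (detrifluoroacetylative diazo transfer) to give 15 without diazomethane.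

**Step 18.** The C9 benzylic C–O bond may ionise on the arene side under BCl3 (chloride formation, quinone methide oligomers), or the alkyl benzyl ethers may cleave incompletely at the low temperature that protects C9. Fallback, from 28 back to 30: use excess BCl3 with C6HMe5 and warm to rt to drive the material deliberately to the benzylic chloride, the 9-(chloromethyl) analogue of conneotricone F5 (all benzyl groups removed, phthalide closed). Then solvolyse F5 with NaHCO3 in THF/H2O at rt; the o-hydroxybenzyl chloride hydrolyses through the quinone methide, with water as the only nucleophile, to 30.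

## Further compounds

F1 | step 12 | 4-(ArA-oxy)-3-[(benzyloxy)methyl]cyclobut-2-en-1-one (racemic) | Cc1cc(OCc2ccccc2)c(C(=O)OCc2ccccc2)c(OC2C(=O)C=C2COCc2ccccc2)c1C(=O)OCC=C
F2 | step 8 | 1-[2-[(benzyloxy)methyl]-3-(tert-butoxy)-3-oxoprop-1-en-1-yl]-4-aza-1-azoniabicyclo[2.2.2]octane 4-methylbenzenesulfonate (alkene geometry not controlled) | CC(C)(C)OC(=O)C(COCc1ccccc1)=C[N+]12CCN(CC1)CC2.Cc1ccc(cc1)S(=O)(=O)[O-]
F3 | step 10 | (3Z)-4-(ArA-oxy)-3-[(benzyloxy)methyl]but-3-en-2-one | Cc1cc(OCc2ccccc2)c(C(=O)OCc2ccccc2)c(O/C=C(/COCc2ccccc2)C(C)=O)c1C(=O)OCC=C
F4 | step 10 | (5Z)-6-(ArA-oxy)-5-[(benzyloxy)methyl]-1,1,1-trifluorohex-5-ene-2,4-dione | Cc1cc(OCc2ccccc2)c(C(=O)OCc2ccccc2)c(O/C=C(/COCc2ccccc2)C(=O)CC(=O)C(F)(F)F)c1C(=O)OCC=C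
F5 | step 18 | 9-(chloromethyl) analogue of conneotricone | Cc1cc(O)c(C(=O)O)c2c1C(=O)Oc1c(CCl)c(O)c3c(c1O2)COC3=O
A1 | alternative 1 | 4-bromo-6-[(benzyloxy)methyl]-7-methoxy-1-oxo-1,3-dihydro-2-benzofuran-5-yl 3-[(benzyloxy)carbonyl]-2,4-dihydroxy-6-methylbenzoate (depside) | Cc1cc(O)c(C(=O)OCc2ccccc2)c(O)c1C(=O)Oc1c(COCc2ccccc2)c(OC)c2C(=O)OCc2c1Br
A2 | alternative 1 | 4-bromo-6-[(benzyloxy)methyl]-5-hydroxy-7-methoxy-2-benzofuran-1(3H)-one | Oc1c(COCc2ccccc2)c(OC)c2C(=O)OCc2c1Br
A3 | alternative 1 | benzyl 2-(2,2-dimethyl-4-oxo-4H-1,3-dioxin-6-yl)-3,5-dioxohexanoate | CC(=O)CC(=O)C(C(=O)OCc1ccccc1)C1=CC(=O)OC(C)(C)O1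
A4 | alternative 2 | depsidone acid: 9-[(benzyloxy)methyl]-3,8-dimethoxy-1-methyl depsidone with phthalide fused at C6–C7 and free 4-carboxylic acid | Cc1cc(OC)c(C(=O)O)c2c1C(=O)Oc1c(COCc3ccccc3)c(OC)c3c(c1O2)COC3=O
A5 | alternative 2 | 6-[(benzyloxy)methyl]-4-[(tert-butyldimethylsilyl)oxy]-7-methoxy-1-oxo-1,3-dihydro-2-benzofuran-5-yl 4-methoxy-6-methyl-3-[(trifluoromethanesulfonyl)oxy]-2-(trimethylsilyl)benzoate | Cc1cc(OC)c(OS(=O)(=O)C(F)(F)F)c([Si](C)(C)C)c1C(=O)Oc1c(COCc2ccccc2)c(OC)c2C(=O)OCc2c1O[Si](C)(C)C(C)(C)C
A6 | alternative 3 | 2-arylbenzofuran fused to the phthalide: benzyl 3-(8-bromo-4-methoxy-5-oxo-5,7-dihydrofuro-fused benzofuran-2-yl)-6-methoxy-2-(methoxymethoxy)-4-methylbenzoate | Cc1cc(OC)c(C(=O)OCc2ccccc2)c(OCOC)c1-c1cc2c(OC)c3C(=O)OCc3c(Br)c2o1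
A7 | alternative 3 | 4-bromo-5-hydroxy-6-iodo-7-methoxy-2-benzofuran-1(3H)-one | Oc1c(I)c(OC)c2C(=O)OCc2c1Br
A8 | alternative 3 | benzyl 3-ethynyl-6-methoxy-2-(methoxymethoxy)-4-methylbenzoate | Cc1cc(OC)c(C(=O)OCc2ccccc2)c(OCOC)c1C#C
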